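**Plan**

- Numbering (furo[3,2-c][1,2]dioxin-6-one): O1–O2–C3(hexadecyl, Me)–C4H2–C4a(Me)–O5–C6(=O)–C7H2–C7a(H)–O1. Ring A is the 1,2-dioxane, ring B the γ-lactone.
- Retrosynthesis: the C16 chain is first traced back to a hexadec-1-ynyl group (C≡C saturation last). Ring A is then cut at C4–C4a and at O2–C3 in one stroke, leaving 2-methyloctadec-1-en-3-yne and a five-carbon enol lactone that already carries the C7a–O1–O2 unit as a silyl peroxide.
- Feature used: C4a is a ketone-level lactone carbon (an acyloxycarbenium ion once an exocyclic C4a=CH2 is protonated) and stands 1,3 to the peroxide-bearing quaternary C3 across the C4 methylene. C4–C3 is therefore a Markovnikov 1,1-disubstituted alkene in disguise, and O2, held on C7a, sits at the right distance to catch the C3 cation in a six-membered ring.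
- Forward: the lactone part is built as a β-peroxy pentynoic acid; ring B closes first (gold cycloisomerisation to the enol lactone), ring A second (cation–olefin–peroxide [4+2] annulation); diimide then saturates the alkyne.
- Stereochemistry: C7a is set by amine catalysis (asymmetric β-peroxidation of an enynal). C4a and C3 are both relayed from it in the annulation (attack syn to the peroxy group; slim alkynyl group axial in the chair-like closure).

Key step: step 8

Assumption: the amine-catalysed β-peroxidation of enals is taken to accept the acetal-type hydroperoxide made in step 1 as peroxide donor, as it accepts other tertiary alkyl hydroperoxides.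

Step 1
Reactants: 1 2,3-dimethylbut-2-ene
Product: 3 2-methoxypropan-2-yl hydroperoxide, via acetone O-oxide 2 (not isolated)
Conditions: O3, MeOH/CH2Cl2, −78 °C; then N2 purge
Reagents that add atoms: ozone [O-][O+]=O; methanol CO
Why: Ozonolysis of the tetrasubstituted alkene gives acetone and acetone O-oxide 2, and methanol traps the carbonyl oxide as the α-methoxy hydroperoxide (Criegee ozonolysis in a participating solvent).

Step 2
Reactants: 4 (E)-pent-2-en-4-yn-1-ol
Product: 5 (E)-pent-2-en-4-ynal
Conditions: activated MnO2 (excess), CH2Cl2, 23 °C; filtered solution used directly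
Reagents that add atoms: none
Why: Activated MnO2 should oxidise the allylic alcohol selectively to the enal without touching the terminal alkyne or the E double bond (allylic oxidation with MnO2).

Step 3
Reactants: 5 (E)-pent-2-en-4-ynal; 3 2-methoxypropan-2-yl hydroperoxide
Product: 6 (S)-3-[(2-methoxypropan-2-yl)peroxy]pent-4-ynal
Conditions: (S)-2-{bis[3,5-bis(trifluoromethyl)phenyl][(trimethylsilyl)oxy]methyl}pyrrolidine (10 mol %), PhCO2H (10 mol %), toluene, 0 °C
Reagents that add atoms: none
Why: The (S)-diarylprolinol silyl ether activates 5 as its s-trans E-iminium ion and hydroperoxide 3 adds in the conjugate sense (amine-catalysed asymmetric β-peroxidation of an enal, oxa-Michael type): the diarylsilyloxymethyl group shields the Re face of C3, so the peroxide should enter on the Si face and give the (S) centre, while the acid co-catalyst protonates the enamine before it can collapse to the epoxide.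

Step 4
Reactants: 6 (S)-3-[(2-methoxypropan-2-yl)peroxy]pent-4-ynal
Product: 8 (S)-3-hydroperoxypent-4-ynoic acid, via peroxyketal carboxylic acid 7 (not isolated)
Conditions: NaClO2, NaH2PO4, 2-methylbut-2-ene, t-BuOH/H2O, 0 °C; then 1 M HCl to pH 2, THF, 0 → 23 °C
Reagents that add atoms: sodium chlorite [Na+].[O-]Cl=O
Why: Chlorous acid should oxidise the aldehyde to the acid without touching the peroxide or the alkyne (Pinnick oxidation, 2-methylbut-2-ene as hypochlorite scavenger), and the acidic work-up hydrolyses the acid-labile peroxyketal to the hydroperoxide (acetal hydrolysis), the stereocentre not being involved.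

Step 5
Reactants: 8 (S)-3-hydroperoxypent-4-ynoic acid
Product: 10 (S)-3-[(triethylsilyl)peroxy]pent-4-ynoic acid, via bis(triethylsilyl) derivative 9 (not isolated)
Conditions: Et3SiOTf (2.1 equiv), 2,6-lutidine, CH2Cl2, −78 °C; then H2O/THF, 0 °C
Reagents that add atoms: triethylsilyl trifluoromethanesulfonate CC[Si](CC)(CC)OS(=O)(=O)C(F)(F)F
Why: Both acidic OH groups are silylated at low temperature with a hindered, weak base (silylation of a hydroperoxide, conditions chosen to avoid base-induced Kornblum–DeLaMare cleavage), and the labile silyl ester of 9 is hydrolysed on aqueous work-up while the silyl peroxide should survive.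

Step 6
Reactants: 10 (S)-3-[(triethylsilyl)peroxy]pent-4-ynoic acid
Product: 11 (S)-5-methylidene-4-[(triethylsilyl)peroxy]oxolan-2-one
Conditions: AuCl (5 mol %), MeCN, 23 °C
Reagents that add atoms: none
Why: π-Activation of the terminal alkyne by monovalent gold and anti attack of the carboxylic acid should close ring B in the 5-exo-dig mode, followed by protodeauration (gold-catalysed cycloisomerisation of a pent-4-ynoic acid), under base-free conditions that avoid β-elimination of the peroxide.

Step 7
Reactants: 12 hexadec-1-yne; 13 2-bromopropene
Product: 14 2-methyloctadec-1-en-3-yne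
Conditions: Pd(PPh3)2Cl2 (2 mol %), CuI (4 mol %), i-Pr2NH, THF, 23 °C
Reagents that add atoms: none
Why: Oxidative addition of zerovalent palladium into the vinyl bromide, transmetalation of the copper acetylide and reductive elimination give the conjugated enyne (Sonogashira coupling).

Step 8
Reactants: 11 (S)-5-methylidene-4-[(triethylsilyl)peroxy]oxolan-2-one; 14 2-methyloctadec-1-en-3-yne
Product: 17 (3S,4aS,7aS)-3-(hexadec-1-yn-1-yl)-3,4a-dimethyltetrahydrofuro[3,2-c][1,2]dioxin-6(3H)-one, via acyloxycarbenium triflate 15 (not isolated), via propargylic cation triflate 16 (not isolated)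
Conditions: 14 (3 equiv), TfOH (1.05 equiv, slow addition), 4 Å MS, CH2Cl2, −78 °C; then sat. aq. NaHCO3
Reagents that add atoms: none
Why: Proposed new method: C-protonation of the exocyclic enol lactone of 11 should give the tertiary five-membered acyloxycarbenium ion 15, which the CH2 terminus of enyne 14 attacks in the Markovnikov (Prins) sense to give the tertiary propargylic cation 16, and the terminal oxygen of the silylperoxy group then captures this cation with loss of Et3SiOTf, so that C4–C4a and O2–C3 form in one polar, stepwise [4+2] annulation. The closest known reaction types are the Lewis acid-mediated [3+2] annulation of peroxycarbenium ions (from silylperoxy ketals) with alkenes, which gives 1,2-dioxolanes by the same silylperoxide capture of a tertiary cation, and the Prins cyclisation; the proposal extends them by one ring atom and to an acyloxycarbenium ion. The only ring closed is the 1,2-dioxane (ring A), by six-membered capture of the cationic carbon by oxygen (formally 6-exo-trig on the allenyl form of 16) through a chair-like arrangement. C4a should be set by attack of 14 on the face of 15 syn to the neighbouring peroxy substituent, the face preferred by π-nucleophiles with five-membered oxocarbenium and N-acyliminium ions that carry a 2-alkoxy group (inside attack on the envelope), and only this adduct can close to the cis-fused bicycle. C3 should be set in the chair in which the 4a-methyl group is equatorial and the lactone oxygen axial: the rod-like alkynyl group, far smaller than methyl in its 1,3-diaxial demand, takes the axial site next to that oxygen and the C3 methyl group the equatorial one, which is the target arrangement. The step needs protonation of the enol lactone in preference to the enyne and bond formation at the enyne CH2 only, which the electron-poor character of the enyne, its use in excess at −78 °C and the stability of the propargylic cation should secure.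

Step 9
Reactants: 17 (3S,4aS,7aS)-3-(hexadec-1-yn-1-yl)-3,4a-dimethyltetrahydrofuro[3,2-c][1,2]dioxin-6(3H)-one
Product: 19 (3R,4aS,7aS)-3-hexadecyl-3,4a-dimethyltetrahydrofuro[3,2-c][1,2]dioxin-6(3H)-one (target), via cis-alkene 18 (not isolated)
Conditions: KO2CN=NCO2K (excess, in portions), AcOH, MeOH/CH2Cl2, 0 → 23 °C
Reagents that add atoms: none
Why: Diimide generated in the flask should transfer H2 suprafacially to the C≡C bond and then to the cis-alkene 18 without reducing the O–O bond or the lactone (diimide reduction), so the three stereocentres are untouched and the change of the C3 descriptor from S to R is due to the priority rules only.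

**Compound list**

1 | 2,3-dimethylbut-2-ene | CC(C)=C(C)C | starting material
2 | acetone O-oxide (carbonyl oxide) | CC(C)=[O+][O-] | intermediate
3 | 2-methoxypropan-2-yl hydroperoxide | COC(C)(C)OO | intermediate
4 | (E)-pent-2-en-4-yn-1-ol | OC/C=C/C#C | starting material
5 | (E)-pent-2-en-4-ynal | O=C/C=C/C#C | intermediate
6 | (S)-3-[(2-methoxypropan-2-yl)peroxy]pent-4-ynal | O=CC[C@@H](C#C)OOC(C)(C)OC | intermediate
7 | (S)-3-[(2-methoxypropan-2-yl)peroxy]pent-4-ynoic acid | OC(=O)C[C@@H](C#C)OOC(C)(C)OC | intermediate
8 | (S)-3-hydroperoxypent-4-ynoic acid | OC(=O)C[C@@H](C#C)OO | intermediate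
9 | triethylsilyl (S)-3-[(triethylsilyl)peroxy]pent-4-ynoate | CC[Si](CC)(CC)OC(=O)C[C@@H](C#C)OO[Si](CC)(CC)CC | intermediate
10 | (S)-3-[(triethylsilyl)peroxy]pent-4-ynoic acid | OC(=O)C[C@@H](C#C)OO[Si](CC)(CC)CC | intermediate
11 | (S)-5-methylidene-4-[(triethylsilyl)peroxy]oxolan-2-one | C=C1OC(=O)C[C@@H]1OO[Si](CC)(CC)CC | intermediate
12 | hexadec-1-yne | C#CCCCCCCCCCCCCCC | starting material
13 | 2-bromopropene | CC(Br)=C | starting material
14 | 2-methyloctadec-1-en-3-yne | C=C(C)C#CCCCCCCCCCCCCCC | intermediate
15 | (4S)-5-methyl-2-oxo-4-[(triethylsilyl)peroxy]-3,4-dihydro-2H-furan-1-ium trifluoromethanesulfonate (cyclic acyloxycarbenium ion) | CC1=[O+]C(=O)C[C@@H]1OO[Si](CC)(CC)CC.[O-]S(=O)(=O)C(F)(F)F | intermediate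
16 | 2-methyl-1-{(2S,3S)-2-methyl-5-oxo-3-[(triethylsilyl)peroxy]oxolan-2-yl}octadec-3-yn-2-ylium trifluoromethanesulfonate (tertiary propargylic cation) | CCCCCCCCCCCCCCC#C[C+](C)C[C@]1(C)OC(=O)C[C@@H]1OO[Si](CC)(CC)CC.[O-]S(=O)(=O)C(F)(F)F | intermediate
17 | (3S,4aS,7aS)-3-(hexadec-1-yn-1-yl)-3,4a-dimethyltetrahydrofuro[3,2-c][1,2]dioxin-6(3H)-one (cis-fused; 3-methyl cis to 4a-methyl) | CCCCCCCCCCCCCCC#C[C@]1(C)C[C@]2(C)OC(=O)C[C@@H]2OO1 | intermediate
18 | (3S,4aS,7aS)-3-[(Z)-hexadec-1-en-1-yl]-3,4a-dimethyltetrahydrofuro[3,2-c][1,2]dioxin-6(3H)-one | CCCCCCCCCCCCCC/C=C\[C@]1(C)C[C@]2(C)OC(=O)C[C@@H]2OO1 | intermediate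
19 | (3R,4aS,7aS)-3-hexadecyl-3,4a-dimethyltetrahydrofuro[3,2-c][1,2]dioxin-6(3H)-one (cis-fused; 3-methyl cis to 4a-methyl) | CCCCCCCCCCCCCCCC[C@]1(C)C[C@]2(C)OC(=O)C[C@@H]2OO1 | target

**Step count**

Total: 9 steps. Longest linear sequence: 7 steps (steps 2, 3, 4, 5, 6, 8, 9); steps 1 and 7 are side branches.

**Steps most likely to fail**

1. Step 8 (proposed new method). What may go wrong:
- protonation of the enyne in place of the enol lactone, followed by cationic oligomerisation;
- attack on the face of the acyloxycarbenium ion anti to the peroxy group;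
- loss of a proton from the propargylic cation before the peroxide oxygen closes ring A;
- acid-induced loss of the allylic silylperoxy group.

Fallback (known chemistry, the two bonds made in separate operations): it sets out from 11.
- Markovnikov addition of HCl (1 equiv, Et2O/CH2Cl2, −78 °C) should give the pseudo-acid chloride (4S)-5-chloro-5-methyl-4-[(triethylsilyl)peroxy]oxolan-2-one F1, used without isolation.
- Trimethyl(2-methylideneoctadecyl)silane F2 is made from commercial [2-(chloromethyl)allyl]trimethylsilane and pentadecylmagnesium bromide with Li2CuCl4 (cat.) in THF.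
- F2 and SnCl4 are added to F1 at −78 °C. Hosomi–Sakurai allylation of the acyloxycarbenium ion forms the C4–C4a bond and should give (4S,5S)-5-methyl-5-(2-methylideneoctadecyl)-4-[(triethylsilyl)peroxy]oxolan-2-one F3. The allylsilane is far more nucleophilic than 14 and loses its silyl group instead of waiting for capture.
- Bu4NF/AcOH (THF, 0 °C) frees (4S,5S)-4-hydroperoxy-5-methyl-5-(2-methylideneoctadecyl)oxolan-2-one F4.
- Cycloperoxymercuration with Hg(OAc)2 in CH2Cl2 closes ring A in the 6-exo-trig mode at the more substituted alkene carbon and forms the O2–C3 bond, giving {[(4aS,7aS)-3-hexadecyl-4a-methyl-6-oxohexahydrofuro[3,2-c][1,2]dioxin-3-yl]methyl}mercury acetate F5.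
- NaBH4/aq. NaOH at 0 °C replaces mercury by hydrogen and returns to the route at 19.

On this path the C3 centre is formed with little control and the radical demercuration has to outrun epoxide formation, so chromatographic removal of the C3 epimer would be needed.

2. Step 3. What may go wrong:
- collapse of the β-peroxy enamine to the epoxy aldehyde;
- 1,6-addition at the alkyne terminus;
- poor face discrimination with the slim alkynyl substituent.

Fallback (resolution in place of asymmetric catalysis): it sets out from 5 and 3.
- Pyrrolidine (20 mol %)/PhCO2H in toluene at 0 °C should give racemic 3-[(2-methoxypropan-2-yl)peroxy]pent-4-ynal F6.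
- Pinnick oxidation with neutral work-up gives racemic 3-[(2-methoxypropan-2-yl)peroxy]pent-4-ynoic acid F7.
- Crystallisation with 1-phenylethylamine as a single enantiomer is expected to deliver the diastereomerically pure salt 1-phenylethylammonium (S)-3-[(2-methoxypropan-2-yl)peroxy]pent-4-ynoate F8. The amine enantiomer that makes the salt of the (S)-acid the less soluble one would be chosen by trial.
- Acidification to pH 2 liberates the acid, hydrolyses the peroxyketal and returns to the route at 8.

3. Step 9. What may go wrong:
- slow or incomplete hydrogen transfer to the alkyne next to the quaternary centre;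
- stalling at the cis-alkene;
- O–O cleavage when the reduction is forced.

Fallback (the reduction is avoided altogether): it sets out from 11.
- 2-Methyloctadec-1-ene F9 is made from commercial octadecan-2-one by Wittig methylenation (Ph3PCH3Br, KOt-Bu, THF).
- F9 is used in place of 14 under the conditions of step 8, so the annulation returns directly to the route at 19.

The price is that methyl and hexadecyl are poorly differentiated in the ring closure, so preparative chromatography would have to remove the C3 epimer.

**Further compounds**

F1 | step 8 | (4S)-5-chloro-5-methyl-4-[(triethylsilyl)peroxy]oxolan-2-one | CC1(Cl)OC(=O)C[C@@H]1OO[Si](CC)(CC)CC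
F2 | step 8 | trimethyl(2-methylideneoctadecyl)silane | C=C(CCCCCCCCCCCCCCCC)C[Si](C)(C)C
F3 | step 8 | (4S,5S)-5-methyl-5-(2-methylideneoctadecyl)-4-[(triethylsilyl)peroxy]oxolan-2-one | CCCCCCCCCCCCCCCCC(=C)C[C@]1(C)OC(=O)C[C@@H]1OO[Si](CC)(CC)CC
F4 | step 8 | (4S,5S)-4-hydroperoxy-5-methyl-5-(2-methylideneoctadecyl)oxolan-2-one | CCCCCCCCCCCCCCCCC(=C)C[C@]1(C)OC(=O)C[C@@H]1OO
F5 | step 8 | {[(4aS,7aS)-3-hexadecyl-4a-methyl-6-oxohexahydrofuro[3,2-c][1,2]dioxin-3-yl]methyl}mercury acetate (both C3 epimers) | CCCCCCCCCCCCCCCCC1(C[Hg]OC(C)=O)C[C@]2(C)OC(=O)C[C@@H]2OO1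
F6 | step 3 | racemic 3-[(2-methoxypropan-2-yl)peroxy]pent-4-ynal | O=CCC(C#C)OOC(C)(C)OC
F7 | step 3 | racemic 3-[(2-methoxypropan-2-yl)peroxy]pent-4-ynoic acid | OC(=O)CC(C#C)OOC(C)(C)OC
F8 | step 3 | 1-phenylethylammonium (S)-3-[(2-methoxypropan-2-yl)peroxy]pent-4-ynoate (one diastereomer; the SMILES omits the configuration of the amine) | CC([NH3+])c1ccccc1.[O-]C(=O)C[C@@H](C#C)OOC(C)(C)OC
F9 | step 9 | 2-methyloctadec-1-ene | C=C(C)CCCCCCCCCCCCCCCC
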